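**Strategy.** Ring B (azepane) is disconnected to a five-membered ring. In pyrido[1,2-a]azepine numbering its tertiary carbinol carbon C9 and the nitrogen-bound C6 are separated by exactly the two methylenes C7 and C8. A C9 ketone with an ester at C6 is therefore the retro-aldol product of a cyclobutanol built from ethylene and the enol C2=C3 bond of an indolizidin-2-one-3-carboxylate. One irradiation forms C6–C7 and C8–C9 and enlarges the pyrrolidinone into ring B. The precursor is the enolised bicyclic β-keto benzyl ester that already carries ring A with its benzyloxypropyl side chain and the (S)-1-silyloxyprop-2-yl group at C1.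

Key step: step 11

**Remarks on the chemistry**
- Labels: ring A piperidine, ring B azepane, ring C cyclopentane, ring D butenolide. Indolizine numbering is used for 17, 18 and 20. Pyrido[1,2-a]azepine numbering (C1–C4 ring A, N5, C6–C10 ring B, C10a) is used from 21 on.
- Assumption: (S)-4-methyldihydrofuran-2(3H)-one (8) and 4-methoxy-3-methylfuran-2(5H)-one (24) are taken as purchasable.
- C6 of 21 and 22 is written as the (R) epimer; either epimer serves, because step 13 turns C6 into a methylene. Tetronate C5 in 25–28 is an epimer mixture, written without configuration, and is erased in step 18.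
- The C6 carboxyl of 21 is δ to the ketone, so it cannot be lost thermally and is removed by decarboxylative reduction.
- The target has the C9 hydroxyl anti to H-10 (trans ring B/C fusion), which an aldol closure onto the ring B ketone would not give. The tetronate is therefore added to the ketone first and ring C is closed on the aldehyde.
- C10a and C10 are set together under thermodynamic control in step 8; the methyl-bearing centre comes from 8.

**Step 1**
Reactants: 1 (R)-2-hydroxybutanoic acid
Product: 2 benzyl (R)-2-(benzyloxy)butanoate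
Conditions: BnBr, Ag2O, Et2O, rt, dark
Reagents that add atoms: benzyl bromide, BrCc1ccccc1
Why: Ag2O-mediated O-alkylation (Williamson type) of both the carboxylate and the hydroxyl proceeds without strong base, so the existing (R) centre should not epimerise.

**Step 2**
Reactants: 2 benzyl (R)-2-(benzyloxy)butanoate
Product: 3 (R)-2-(benzyloxy)butanal
Conditions: iBu2AlH, CH2Cl2, −78 °C; aq. potassium sodium tartrate
Reagents that add atoms: none
Why: Partial hydride reduction of an α-alkoxy ester at −78 °C should stop at the chelated hemiacetal aluminate, which releases the aldehyde on work-up; the crude aldehyde is used at once to avoid α-epimerisation.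

**Step 3**
Reactants: 3 (R)-2-(benzyloxy)butanal; 4 2-methylpropane-2-sulfinamide (enantiomer matched to 3 for the addition in step 4)
Product: 5 (E)-N-[(R)-2-(benzyloxy)butylidene]-2-methylpropane-2-sulfinamide
Conditions: CuSO4, CH2Cl2, rt
Reagents that add atoms: none
Why: Dehydrative condensation of an aldehyde with tert-butanesulfinamide gives the (E)-N-sulfinyl aldimine under mild Lewis-acidic conditions and creates no new stereocentre.

**Step 4**
Reactants: 5 (E)-N-[(R)-2-(benzyloxy)butylidene]-2-methylpropane-2-sulfinamide; 6 5-bromopent-1-ene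
Product: 7 N-[(3R,4R)-3-(benzyloxy)non-8-en-4-yl]-2-methylpropane-2-sulfinamide
Conditions: Mg, Et2O (on 6); then 5, CH2Cl2, −78 → −40 °C; aq. NH4Cl
Reagents that add atoms: none
Why: Grignard 1,2-addition to an α-alkoxy N-sulfinyl aldimine under Cram-chelate control: magnesium held between the imine nitrogen and the benzyloxy oxygen exposes the face anti to the ethyl group, which is also the face left open by the sulfinyl group of matched handedness when S=O lies syn-coplanar with C=N, so the amine-bearing centre should form as (R), syn to the ether.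

**Step 5**
Reactants: 8 (S)-4-methyldihydrofuran-2(3H)-one
Product: 9 (3R,4S)-3-[(dimethylamino)methyl]-4-methyldihydrofuran-2(3H)-one
Conditions: LiN(iPr)2, THF, −78 °C; dimethyl(methylene)ammonium iodide, −78 °C → rt
Reagents that add atoms: dimethyl(methylene)ammonium iodide, C=[N+](C)C.[I-]
Why: Mannich aminomethylation of the lithium lactone enolate with a preformed iminium salt should occur anti to the 4-methyl group; the new centre is removed in step 6.

**Step 6**
Reactants: 9 (3R,4S)-3-[(dimethylamino)methyl]-4-methyldihydrofuran-2(3H)-one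
Product: 11 (S)-4-methyl-3-methylenedihydrofuran-2(3H)-one, via ammonium iodide 10 (not isolated)
Conditions: MeI, MeOH, rt; then aq. NaHCO3, CH2Cl2, rt
Reagents that add atoms: none
Why: N-Methylation followed by base-induced β-elimination of the ammonium salt (Hofmann type, E1cB) gives the α-methylene lactone, and NaHCO3 is too weak a base to touch the γ stereocentre.

**Step 7**
Reactants: 7 N-[(3R,4R)-3-(benzyloxy)non-8-en-4-yl]-2-methylpropane-2-sulfinamide; 11 (S)-4-methyl-3-methylenedihydrofuran-2(3H)-one
Product: 12 N-[(3R,4R,E)-3-(benzyloxy)-8-[(S)-4-methyl-2-oxodihydrofuran-3(2H)-ylidene]octan-4-yl]-2-methylpropane-2-sulfinamide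
Conditions: second-generation Hoveyda–Grubbs catalyst (5 mol%), 2,6-dichloro-1,4-benzoquinone (10 mol%), 11 (3 equiv), CH2Cl2, 40 °C
Reagents that add atoms: none
Why: Olefin cross-metathesis of a terminal alkene with a 1,1-disubstituted α-methylene lactone is driven by loss of ethylene, and the benzoquinone suppresses double-bond migration that would endanger the methyl-bearing centre.

**Step 8**
Reactants: 12 N-[(3R,4R,E)-3-(benzyloxy)-8-[(S)-4-methyl-2-oxodihydrofuran-3(2H)-ylidene]octan-4-yl]-2-methylpropane-2-sulfinamide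
Product: 14 (3R,4S)-3-[(2S,6R)-6-[(R)-1-(benzyloxy)propyl]piperidin-2-yl]-4-methyldihydrofuran-2(3H)-one, via amino alkylidene lactone 13 (not isolated)
Conditions: HCl (4 M in dioxane), MeOH, 0 °C; evaporate; Et3N, MeCN, 60 °C
Reagents that add atoms: none
Why: Acidolysis of the sulfinamide and intramolecular aza-Michael addition (6-exo-trig) of the freed amine to the alkylidene lactone; the addition is reversible and the lactone α-position epimerisable, so piperidine C2 and the lactone α-carbon should settle under thermodynamic control as the 2,6-cis diequatorial piperidine and the trans-3,4-disubstituted lactone.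

**Step 9**
Reactants: 14 (3R,4S)-3-[(2S,6R)-6-[(R)-1-(benzyloxy)propyl]piperidin-2-yl]-4-methyldihydrofuran-2(3H)-one; 15 benzyl bromoacetate
Product: 16 benzyl 2-[(2R,6S)-2-[(R)-1-(benzyloxy)propyl]-6-[(3R,4S)-4-methyl-2-oxooxolan-3-yl]piperidin-1-yl]acetate
Conditions: K2CO3, NaI (cat.), MeCN, 70 °C
Reagents that add atoms: none
Why: SN2 N-alkylation of the secondary amine by an α-bromo ester, helped by iodide catalysis at the hindered 2,6-disubstituted nitrogen, touches no stereocentre.

**Step 10**
Reactants: 16 benzyl 2-[(2R,6S)-2-[(R)-1-(benzyloxy)propyl]-6-[(3R,4S)-4-methyl-2-oxooxolan-3-yl]piperidin-1-yl]acetate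
Product: 18 benzyl (1R,5R,8aS)-5-[(R)-1-(benzyloxy)propyl]-1-[(S)-1-(tert-butyldimethylsilyloxy)propan-2-yl]-2-hydroxy-1,5,6,7,8,8a-hexahydroindolizine-3-carboxylate (enol form of the β-keto ester), via hydroxy enol ester 17 (not isolated)
Conditions: KOtBu (2.2 equiv), THF, 0 °C → rt; AcOH; then TBSCl, imidazole, rt
Reagents that add atoms: tert-butyldimethylsilyl chloride, C[Si](C)(Cl)C(C)(C)C
Why: Dieckmann-type intramolecular Claisen condensation in which the glycinate enolate is acylated by the lactone carbonyl (5-exo-trig), driven by formation of the stabilised β-keto ester enolate and followed by selective silylation of the released primary alcohol; C1 is already the thermodynamic epimer in 16 and is shielded from base in the product enolate.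

**Step 11**
Reactants: 18 benzyl (1R,5R,8aS)-5-[(R)-1-(benzyloxy)propyl]-1-[(S)-1-(tert-butyldimethylsilyloxy)propan-2-yl]-2-hydroxy-1,5,6,7,8,8a-hexahydroindolizine-3-carboxylate; 19 ethylene
Product: 21 benzyl (4R,6R,10R,10aS)-4-[(R)-1-(benzyloxy)propyl]-10-[(S)-1-(tert-butyldimethylsilyloxy)propan-2-yl]-9-oxoperhydropyrido[1,2-a]azepine-6-carboxylate, via cyclobutanol 20 (not isolated)
Conditions: CF3CO2H (1.2 equiv), ethylene (sat.), CH2Cl2, −40 °C, hν (254 nm, quartz); aq. NaHCO3
Reagents that add atoms: none
Why: Proposed new method: the N-protonated enol ester, excited at 254 nm (π,π*), should add ethylene stepwise through a 1,4-biradical to the cis-fused bicyclo[3.2.0] cyclobutanol 20, in which the bond shared by the four- and five-membered rings joins a hydroxyl-bearing donor carbon to an ester-bearing acceptor carbon and should therefore break by strain-driven retro-aldol cleavage, leaving the two ethylene carbons between the ketone carbon C9 and the nitrogen-bound C6. The closest known reaction type is the de Mayo reaction of enolised 1,3-diketones with alkenes, which has not been shown for an α-amino β-keto ester. Ring B is closed by ring enlargement and not by direct cyclisation: the (2+2) cycloaddition closes a four-membered ring on the enol face opposite the indolizine C1 side chain and the ring A methylene, and cleavage of the ring-fusion bond merges it with the five-membered ring into the azepanone. The one new stereocentre, C6, is set by ketonisation of the ester enol and is not relied on because step 13 removes it. The step needs selective excitation of the enol chromophore, which is expected to absorb far more strongly at 254 nm than the two benzyl groups, freedom from amine quenching, which protonation by trifluoroacetic acid secures, and no regiochemical choice, which symmetrical ethylene guarantees; C10 and C10a stay untouched because the enol is fixed between C2 and C3.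

**Step 12**
Reactants: 21 benzyl (4R,6R,10R,10aS)-4-[(R)-1-(benzyloxy)propyl]-10-[(S)-1-(tert-butyldimethylsilyloxy)propan-2-yl]-9-oxoperhydropyrido[1,2-a]azepine-6-carboxylate
Product: 22 (4R,6R,10R,10aS)-10-[(S)-1-(tert-butyldimethylsilyloxy)propan-2-yl]-4-[(R)-1-hydroxypropyl]-9-oxoperhydropyrido[1,2-a]azepine-6-carboxylic acid
Conditions: H2 (1 atm), Pd(OH)2/C, EtOH/EtOAc, rt
Reagents that add atoms: none
Why: Hydrogenolysis cleaves the benzyl ester and the benzyl ether while ketone, silyl ether and stereocentres are inert, and the amino acid formed keeps the nitrogen protonated so that it should not retard ether cleavage.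

**Step 13**
Reactants: 22 (4R,6R,10R,10aS)-10-[(S)-1-(tert-butyldimethylsilyloxy)propan-2-yl]-4-[(R)-1-hydroxypropyl]-9-oxoperhydropyrido[1,2-a]azepine-6-carboxylic acid
Product: 23 (4R,10R,10aS)-10-[(S)-1-(tert-butyldimethylsilyloxy)propan-2-yl]-4-[(R)-1-hydroxypropyl]perhydropyrido[1,2-a]azepin-9-one
Conditions: 9-mesityl-10-methylacridinium perchlorate (5 mol%), bis(4-chlorophenyl) disulfide (10 mol%), 2,6-lutidine (20 mol%), CF3CH2OH/ClCH2CH2Cl, blue LEDs (450 nm), rt
Reagents that add atoms: none
Why: Photoredox decarboxylative reduction of an α-amino acid: single-electron oxidation of the ammonium carboxylate releases CO2 and an α-amino radical at C6, which takes a hydrogen atom from the aryl thiol co-catalyst, so the C6 centre disappears.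

**Step 14**
Reactants: 23 (4R,10R,10aS)-10-[(S)-1-(tert-butyldimethylsilyloxy)propan-2-yl]-4-[(R)-1-hydroxypropyl]perhydropyrido[1,2-a]azepin-9-one; 24 4-methoxy-3-methylfuran-2(5H)-one
Product: 25 5-[(4R,9S,10R,10aS)-10-[(S)-1-(tert-butyldimethylsilyloxy)propan-2-yl]-9-hydroxy-4-[(R)-1-hydroxypropyl]perhydropyrido[1,2-a]azepin-9-yl]-4-methoxy-3-methylfuran-2(5H)-one
Conditions: 24 (2.3 equiv), LiN(iPr)2 (2.2 equiv), THF, −78 °C; then 23, −78 °C; AcOH, −78 °C
Reagents that add atoms: none
Why: Aldol-type 1,2-addition of the C5-lithiated tetronate (lithium furanolate) to the ring B ketone; equatorial attack trans to the C10 substituent, on the face not shielded by the axial C1 methylene of ring A, should give the (9S) tertiary alcohol with the hydroxyl anti to H-10, while tetronate C5 forms as a mixture that is erased in step 18.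

**Step 15**
Reactants: 25 5-[(4R,9S,10R,10aS)-10-[(S)-1-(tert-butyldimethylsilyloxy)propan-2-yl]-9-hydroxy-4-[(R)-1-hydroxypropyl]perhydropyrido[1,2-a]azepin-9-yl]-4-methoxy-3-methylfuran-2(5H)-one
Product: 26 5-[(4R,9S,10R,10aS)-9-(tert-butyldimethylsilyloxy)-4-[(R)-1-(tert-butyldimethylsilyloxy)propyl]-10-[(S)-1-(tert-butyldimethylsilyloxy)propan-2-yl]perhydropyrido[1,2-a]azepin-9-yl]-4-methoxy-3-methylfuran-2(5H)-one
Conditions: TBSOTf (4 equiv), 2,6-lutidine, CH2Cl2, 0 °C → rt
Reagents that add atoms: tert-butyldimethylsilyl trifluoromethanesulfonate, C[Si](C)(OS(=O)(=O)C(F)(F)F)C(C)(C)C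
Why: Silylation of the secondary and the tertiary hydroxyl with a silyl triflate and a hindered pyridine base blocks retro-aldol loss of the tetronate and oxidation of the side-chain carbinol in the following steps.

**Step 16**
Reactants: 26 5-[(4R,9S,10R,10aS)-9-(tert-butyldimethylsilyloxy)-4-[(R)-1-(tert-butyldimethylsilyloxy)propyl]-10-[(S)-1-(tert-butyldimethylsilyloxy)propan-2-yl]perhydropyrido[1,2-a]azepin-9-yl]-4-methoxy-3-methylfuran-2(5H)-one
Product: 27 5-[(4R,9S,10R,10aS)-9-(tert-butyldimethylsilyloxy)-4-[(R)-1-(tert-butyldimethylsilyloxy)propyl]-10-[(S)-1-hydroxypropan-2-yl]perhydropyrido[1,2-a]azepin-9-yl]-4-methoxy-3-methylfuran-2(5H)-one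
Conditions: HF·pyridine, pyridine, THF, 0 °C
Reagents that add atoms: none
Why: Sterically controlled selective desilylation, in which buffered HF·pyridine should cleave the primary silyl ether much faster than the hindered secondary and tertiary ones.

**Step 17**
Reactants: 27 5-[(4R,9S,10R,10aS)-9-(tert-butyldimethylsilyloxy)-4-[(R)-1-(tert-butyldimethylsilyloxy)propyl]-10-[(S)-1-hydroxypropan-2-yl]perhydropyrido[1,2-a]azepin-9-yl]-4-methoxy-3-methylfuran-2(5H)-one
Product: 28 (S)-2-[(4R,9S,10R,10aS)-9-(tert-butyldimethylsilyloxy)-4-[(R)-1-(tert-butyldimethylsilyloxy)propyl]-9-(3-methoxy-4-methyl-5-oxo-2,5-dihydrofuran-2-yl)perhydropyrido[1,2-a]azepin-10-yl]propanal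
Conditions: Dess–Martin periodinane, NaHCO3, CH2Cl2, 0 °C → rt
Reagents that add atoms: none
Why: Dess–Martin oxidation converts the primary alcohol into the aldehyde under buffered conditions that should not epimerise the α-methyl centre; the aldehyde is used directly.

**Step 18**
Reactants: 28 (S)-2-[(4R,9S,10R,10aS)-9-(tert-butyldimethylsilyloxy)-4-[(R)-1-(tert-butyldimethylsilyloxy)propyl]-9-(3-methoxy-4-methyl-5-oxo-2,5-dihydrofuran-2-yl)perhydropyrido[1,2-a]azepin-10-yl]propanal
Product: 29 bis-TBS ether of 30 (silyl groups on the C9 tertiary oxygen and on the side-chain oxygen; every centre arranged as in 30)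
Conditions: LiN(SiMe3)2 (1.1 equiv), THF, −78 °C; AcOH, −78 °C
Reagents that add atoms: none
Why: Intramolecular aldol addition (5-exo-trig) of the lithium furanolate generated at tetronate C5 to the aldehyde closes ring C onto the trans-diequatorial substituents set in step 14; a lithium bridge between the methoxy and aldehyde oxygens should place the new hydroxyl on the methoxy side while the methoxy-bearing carbon avoids the tertiary silyl ether, giving the spiro centre and the carbinol centre as in the target.

**Step 19**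
Reactants: 29 bis-TBS ether of 30
Product: 30 CNP0267781.1 (target)
Conditions: HF·pyridine (excess), THF, 0 → 40 °C
Reagents that add atoms: none
Why: Acidic fluoride cleavage of the remaining secondary and tertiary silyl ethers, chosen over basic fluoride to avoid retro-aldol opening of the two tetronate aldol units.

**Compound list**
1 | (R)-2-hydroxybutanoic acid | CC[C@@H](O)C(=O)O | starting material
2 | benzyl (R)-2-(benzyloxy)butanoate | CC[C@@H](OCc1ccccc1)C(=O)OCc1ccccc1 | intermediate
3 | (R)-2-(benzyloxy)butanal | CC[C@@H](OCc1ccccc1)C=O | intermediate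
4 | 2-methylpropane-2-sulfinamide (one enantiomer; sulfur drawn without its configuration here and in 5, 7 and 12) | CC(C)(C)S(N)=O | starting material
5 | (E)-N-[(R)-2-(benzyloxy)butylidene]-2-methylpropane-2-sulfinamide | CC[C@@H](OCc1ccccc1)/C=N/S(=O)C(C)(C)C | intermediate
6 | 5-bromopent-1-ene | C=CCCCBr | starting material
7 | N-[(3R,4R)-3-(benzyloxy)non-8-en-4-yl]-2-methylpropane-2-sulfinamide | CC[C@@H](OCc1ccccc1)[C@@H](CCCC=C)NS(=O)C(C)(C)C | intermediate
8 | (S)-4-methyldihydrofuran-2(3H)-one | O=C1C[C@H](C)CO1 | starting material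
9 | (3R,4S)-3-[(dimethylamino)methyl]-4-methyldihydrofuran-2(3H)-one | O=C1[C@@H](CN(C)C)[C@H](C)CO1 | intermediate
10 | trimethyl{[(3R,4S)-4-methyl-2-oxooxolan-3-yl]methyl}ammonium iodide | O=C1[C@@H](C[N+](C)(C)C)[C@H](C)CO1.[I-] | intermediate (not isolated)
11 | (S)-4-methyl-3-methylenedihydrofuran-2(3H)-one | C=C1[C@H](C)COC1=O | intermediate
12 | N-[(3R,4R,E)-3-(benzyloxy)-8-[(S)-4-methyl-2-oxodihydrofuran-3(2H)-ylidene]octan-4-yl]-2-methylpropane-2-sulfinamide | CC[C@@H](OCc1ccccc1)[C@@H](CCC/C=C2\[C@H](C)COC2=O)NS(=O)C(C)(C)C | intermediate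
13 | (S,E)-3-[(5R,6R)-5-amino-6-(benzyloxy)octylidene]-4-methyldihydrofuran-2(3H)-one (formed as its hydrochloride) | CC[C@@H](OCc1ccccc1)[C@H](N)CCC/C=C2\[C@H](C)COC2=O | intermediate (not isolated)
14 | (3R,4S)-3-[(2S,6R)-6-[(R)-1-(benzyloxy)propyl]piperidin-2-yl]-4-methyldihydrofuran-2(3H)-one | CC[C@@H](OCc1ccccc1)[C@H]2CCC[C@H](N2)[C@H]3[C@H](C)COC3=O | intermediate
15 | benzyl bromoacetate | BrCC(=O)OCc1ccccc1 | starting material
16 | benzyl 2-[(2R,6S)-2-[(R)-1-(benzyloxy)propyl]-6-[(3R,4S)-4-methyl-2-oxooxolan-3-yl]piperidin-1-yl]acetate | CC[C@@H](OCc1ccccc1)[C@H]2CCC[C@@H]([C@H]3[C@H](C)COC3=O)N2CC(=O)OCc4ccccc4 | intermediate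
17 | benzyl (1R,5R,8aS)-5-[(R)-1-(benzyloxy)propyl]-2-hydroxy-1-[(S)-1-hydroxypropan-2-yl]-1,5,6,7,8,8a-hexahydroindolizine-3-carboxylate (formed as its dipotassium salt) | CC[C@@H](OCc1ccccc1)[C@H]2CCC[C@H]3[C@@H]([C@H](C)CO)C(O)=C(C(=O)OCc4ccccc4)N23 | intermediate (not isolated)
18 | benzyl (1R,5R,8aS)-5-[(R)-1-(benzyloxy)propyl]-1-[(S)-1-(tert-butyldimethylsilyloxy)propan-2-yl]-2-hydroxy-1,5,6,7,8,8a-hexahydroindolizine-3-carboxylate | CC[C@@H](OCc1ccccc1)[C@H]2CCC[C@H]3[C@@H]([C@H](C)CO[Si](C)(C)C(C)(C)C)C(O)=C(C(=O)OCc4ccccc4)N23 | intermediate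
19 | ethylene | C=C | starting material
20 | cyclobutanol photoadduct of 18 and ethylene: cis-fused bicyclo[3.2.0] unit with OH on indolizine C2 and CO2Bn on C3, the CH2–CH2 bridge on the face opposite the C1 side chain | CC[C@@H](OCc1ccccc1)[C@H]2CCC[C@H]3[C@@H]([C@H](C)CO[Si](C)(C)C(C)(C)C)[C@]5(O)CC[C@]5(C(=O)OCc4ccccc4)N23 | intermediate (not isolated)
21 | benzyl (4R,6R,10R,10aS)-4-[(R)-1-(benzyloxy)propyl]-10-[(S)-1-(tert-butyldimethylsilyloxy)propan-2-yl]-9-oxoperhydropyrido[1,2-a]azepine-6-carboxylate | CC[C@@H](OCc1ccccc1)[C@H]2CCC[C@H]3[C@@H]([C@H](C)CO[Si](C)(C)C(C)(C)C)C(=O)CC[C@H](C(=O)OCc4ccccc4)N23 | intermediate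
22 | (4R,6R,10R,10aS)-10-[(S)-1-(tert-butyldimethylsilyloxy)propan-2-yl]-4-[(R)-1-hydroxypropyl]-9-oxoperhydropyrido[1,2-a]azepine-6-carboxylic acid | CC[C@@H](O)[C@H]2CCC[C@H]3[C@@H]([C@H](C)CO[Si](C)(C)C(C)(C)C)C(=O)CC[C@H](C(=O)O)N23 | intermediate
23 | (4R,10R,10aS)-10-[(S)-1-(tert-butyldimethylsilyloxy)propan-2-yl]-4-[(R)-1-hydroxypropyl]perhydropyrido[1,2-a]azepin-9-one | CC[C@@H](O)[C@H]2CCC[C@H]3[C@@H]([C@H](C)CO[Si](C)(C)C(C)(C)C)C(=O)CCCN23 | intermediate
24 | 4-methoxy-3-methylfuran-2(5H)-one | COC1=C(C)C(=O)OC1 | starting material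
25 | 5-[(4R,9S,10R,10aS)-10-[(S)-1-(tert-butyldimethylsilyloxy)propan-2-yl]-9-hydroxy-4-[(R)-1-hydroxypropyl]perhydropyrido[1,2-a]azepin-9-yl]-4-methoxy-3-methylfuran-2(5H)-one (both epimers at furanone C5) | CC[C@@H](O)[C@H]2CCC[C@H]3[C@@H]([C@H](C)CO[Si](C)(C)C(C)(C)C)[C@](O)(C5OC(=O)C(C)=C5OC)CCCN23 | intermediate
26 | 5-[(4R,9S,10R,10aS)-9-(tert-butyldimethylsilyloxy)-4-[(R)-1-(tert-butyldimethylsilyloxy)propyl]-10-[(S)-1-(tert-butyldimethylsilyloxy)propan-2-yl]perhydropyrido[1,2-a]azepin-9-yl]-4-methoxy-3-methylfuran-2(5H)-one | CC[C@@H](O[Si](C)(C)C(C)(C)C)[C@H]2CCC[C@H]3[C@@H]([C@H](C)CO[Si](C)(C)C(C)(C)C)[C@](O[Si](C)(C)C(C)(C)C)(C5OC(=O)C(C)=C5OC)CCCN23 | intermediate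
27 | 5-[(4R,9S,10R,10aS)-9-(tert-butyldimethylsilyloxy)-4-[(R)-1-(tert-butyldimethylsilyloxy)propyl]-10-[(S)-1-hydroxypropan-2-yl]perhydropyrido[1,2-a]azepin-9-yl]-4-methoxy-3-methylfuran-2(5H)-one | CC[C@@H](O[Si](C)(C)C(C)(C)C)[C@H]2CCC[C@H]3[C@@H]([C@H](C)CO)[C@](O[Si](C)(C)C(C)(C)C)(C5OC(=O)C(C)=C5OC)CCCN23 | intermediate
28 | (S)-2-[(4R,9S,10R,10aS)-9-(tert-butyldimethylsilyloxy)-4-[(R)-1-(tert-butyldimethylsilyloxy)propyl]-9-(3-methoxy-4-methyl-5-oxo-2,5-dihydrofuran-2-yl)perhydropyrido[1,2-a]azepin-10-yl]propanal | CC[C@@H](O[Si](C)(C)C(C)(C)C)[C@H]2CCC[C@H]3[C@@H]([C@H](C)C=O)[C@](O[Si](C)(C)C(C)(C)C)(C5OC(=O)C(C)=C5OC)CCCN23 | intermediate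
29 | bis-TBS ether of 30 (silyl groups on the C9 tertiary oxygen and on the side-chain oxygen) | CC[C@@H](O[Si](C)(C)C(C)(C)C)[C@H]1CCC[C@H]2[C@H]3[C@H](C)[C@H](O)[C@@]4(OC(=O)C(C)=C4OC)[C@]3(O[Si](C)(C)C(C)(C)C)CCCN12 | intermediate
30 | CNP0267781.1 | CC[C@@H](O)[C@H]1CCC[C@H]2[C@H]3[C@H](C)[C@H](O)[C@@]4(OC(=O)C(C)=C4OC)[C@]3(O)CCCN12 | target

**Step count and risks**
Total steps: 19. Longest linear sequence: 17 steps (steps 1–4 and 7–19, from 1 to 30); steps 5 and 6 make the lactone fragment 11.

Steps most likely to fail: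

1. Step 11 (Proposed new method). The photoreaction may stall because too little of the ammonium salt is present as the enol, because the excited enol decays without adding ethylene, or because the product ketone is degraded on prolonged irradiation. The fallback uses known chemistry, sets out from 14 and returns at 23. N-Alkylation of 14 with methyl 4-bromobutanoate (K2CO3, NaI, MeCN, 70 °C) gives the piperidinylbutanoate lactone F1. A Dieckmann-type Claisen cyclisation of its ester enolate onto the lactone carbonyl (KOtBu, THF; AcOH; TBSCl, imidazole) closes ring B directly as the seven-membered β-keto ester F2. Krapcho dealkoxycarbonylation (LiCl, wet DMSO, 130 °C) gives the O-benzyl ketone F3. Hydrogenolysis (H2, Pd(OH)2/C, EtOH, AcOH 1 equiv) removes the benzyl ether and rejoins the route at 23.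

2. Step 18. The ring closure may suffer from poor facial selectivity at the new carbinol carbon, and from enolisation of the aldehyde by the amide base. The fallback sets out from 29 as obtained (both carbinol epimers) and returns at 30. Dess–Martin oxidation converges the epimers on the spiro ketone F4. HF·pyridine removes both silyl groups to give the keto diol F5. Hydroxyl-directed reduction with Me4NBH(OAc)3 (AcOH/MeCN, −30 °C) delivers hydride from the face of the C9 hydroxyl, so the 1,3-anti diol of 30 should result. The stereocentre is then set by directed reduction and no longer by the aldol.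

3. Step 14. The addition may be lost to enolisation of the hindered ketone by the basic furanolate, or to reversal of the addition before the quench. The fallback sets out from 24 and 23 and returns at 25. Radical bromination of 24 (N-bromosuccinimide, azobisisobutyronitrile cat., PhCF3, 80 °C) gives 5-bromo-4-methoxy-3-methylfuran-2(5H)-one F6. Reductive coupling of F6 with 23 by SmI2 (THF, −78 °C; Barbier/Reformatsky type) forms the same carbon–carbon bond under non-basic conditions and gives 25.

**Further compounds**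
F1 | step 11 | methyl 4-[(2R,6S)-2-[(R)-1-(benzyloxy)propyl]-6-[(3R,4S)-4-methyl-2-oxooxolan-3-yl]piperidin-1-yl]butanoate | CC[C@@H](OCc1ccccc1)[C@H]2CCC[C@@H]([C@H]3[C@H](C)COC3=O)N2CCCC(=O)OC
F2 | step 11 | methyl (4R,10R,10aS)-4-[(R)-1-(benzyloxy)propyl]-10-[(S)-1-(tert-butyldimethylsilyloxy)propan-2-yl]-9-oxoperhydropyrido[1,2-a]azepine-8-carboxylate (C8 epimers and enol) | CC[C@@H](OCc1ccccc1)[C@H]2CCC[C@H]3[C@@H]([C@H](C)CO[Si](C)(C)C(C)(C)C)C(=O)C(C(=O)OC)CCN23
F3 | step 11 | (4R,10R,10aS)-4-[(R)-1-(benzyloxy)propyl]-10-[(S)-1-(tert-butyldimethylsilyloxy)propan-2-yl]perhydropyrido[1,2-a]azepin-9-one | CC[C@@H](OCc1ccccc1)[C@H]2CCC[C@H]3[C@@H]([C@H](C)CO[Si](C)(C)C(C)(C)C)C(=O)CCCN23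
F4 | step 18 | ring C ketone corresponding to 29 (carbinol carbon oxidised, both silyl ethers kept) | CC[C@@H](O[Si](C)(C)C(C)(C)C)[C@H]1CCC[C@H]2[C@H]3[C@H](C)C(=O)[C@@]4(OC(=O)C(C)=C4OC)[C@]3(O[Si](C)(C)C(C)(C)C)CCCN12
F5 | step 18 | ring C ketone corresponding to 30 (keto diol) | CC[C@@H](O)[C@H]1CCC[C@H]2[C@H]3[C@H](C)C(=O)[C@@]4(OC(=O)C(C)=C4OC)[C@]3(O)CCCN12
F6 | step 14 | 5-bromo-4-methoxy-3-methylfuran-2(5H)-one (racemic) | COC1=C(C)C(=O)OC1Br
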